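Everything rests on cutting ring A at two neighbouring carbons: the diaryl ether bond C6–O and the bond from C1 to the ester carbon. Ring A carries OH at C2, CO2Me at C1 and the aryloxy oxygen at C6 in an unbroken row, which is the imprint of a 3-alkoxybenzyne that has taken a nucleophile at its far carbon and an electrophile at its near one. In a single operation the ring B phenoxide and CO2 are added across 3-benzyloxy-5-methylbenzyne, delivering the complete diaryl ether benzoic acid. The precursors are an orcinol-derived 2-silylaryl triflate and a 2,6-disubstituted ring B phenol bearing a benzyl ether and a silyl-protected hydroxymethyl group.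

Key step: step 10

Remark: ring B is built from 2-hydroxy-4-methoxybenzaldehyde, because only this isomer leaves the methoxy group para to the phenol oxygen after benzylation, Dakin-type oxidation and ortho-formylation (the 5-methoxy isomer would place it meta); carbon dioxide and palmitoyl chloride are numbered as starting materials, and no compound in the route has a stereocentre.

Step 1
Reactants: 1 orcinol (5-methylbenzene-1,3-diol)
Product: 2 3-(benzyloxy)-5-methylphenol
Conditions: BnBr (0.5 equiv), K2CO3, acetone, reflux
Reagents that add atoms: benzyl bromide, BrCc1ccccc1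
Why: Williamson ether synthesis in which an excess of the symmetrical diol keeps dialkylation low, the monoether being separated from recoverable orcinol and a little dibenzyl ether.

Step 2
Reactants: 2 3-(benzyloxy)-5-methylphenol
Product: 3 3-(benzyloxy)-5-methylphenyl propan-2-ylcarbamate
Conditions: i-PrNCO, Et3N (cat.), CH2Cl2, rt
Reagents that add atoms: isopropyl isocyanate, CC(C)N=C=O
Why: Base-catalysed addition of the phenol to the isocyanate (carbamoylation) installs an N-monoalkyl carbamate that directs metalation and can later be removed by E1cB elimination.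

Step 3
Reactants: 3 3-(benzyloxy)-5-methylphenyl propan-2-ylcarbamate
Product: 7 3-(benzyloxy)-5-methyl-2-(trimethylsilyl)phenyl propan-2-ylcarbamate, via N-silyl carbamate 4 (not isolated), via aryllithium 5 (not isolated), via bis-silyl carbamate 6 (not isolated)
Conditions: TBSOTf, TMEDA, Et2O, 0 °C to rt; then n-BuLi, TMEDA, −78 °C; then TMSCl, −78 °C to rt; aq NaHSO4
Reagents that add atoms: chlorotrimethylsilane, C[Si](C)(C)Cl
Why: Directed ortho-metalation in which in situ N-silylation masks the N–H, n-BuLi/TMEDA removes the proton at C2 (the only position flanked by the carbamate and the benzyloxy oxygen) at a temperature too low for anionic Fries shift or benzylic deprotonation, TMSCl traps the aryllithium and the N–Si bond is hydrolysed on acidic work-up.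

Step 4
Reactants: 7 3-(benzyloxy)-5-methyl-2-(trimethylsilyl)phenyl propan-2-ylcarbamate
Product: 9 3-(benzyloxy)-5-methyl-2-(trimethylsilyl)phenyl trifluoromethanesulfonate, via silylphenol 8 (not isolated)
Conditions: Et2NH, DBU, MeCN, 40 °C; then PhNTf2, rt
Reagents that add atoms: N-phenylbis(trifluoromethanesulfonimide), O=S(=O)(N(c1ccccc1)S(=O)(=O)C(F)(F)F)C(F)(F)F
Why: DBU induces E1cB loss of isopropyl isocyanate (scavenged by Et2NH as a urea) and the phenoxide set free is O-triflated in the same flask, the standard carbamate cleavage–triflation finish for 2-silylaryl triflates.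

Step 5
Reactants: 10 2-hydroxy-4-methoxybenzaldehyde
Product: 11 2-(benzyloxy)-4-methoxybenzaldehyde
Conditions: BnBr, K2CO3, DMF, rt
Reagents that add atoms: benzyl bromide, BrCc1ccccc1
Why: Williamson ether synthesis on the only hydroxyl group, a routine alkylation of a salicylaldehyde.

Step 6
Reactants: 11 2-(benzyloxy)-4-methoxybenzaldehyde
Product: 13 2-(benzyloxy)-4-methoxyphenol, via aryl formate 12 (not isolated)
Conditions: mCPBA, CH2Cl2, 0 °C to rt; aq NaHCO3 wash; then K2CO3 (cat.), MeOH, rt
Reagents that add atoms: 3-chloroperoxybenzoic acid, O=C(OO)c1cccc(Cl)c1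
Why: Baeyer–Villiger (Dakin-type) oxidation in which the electron-rich 2,4-dialkoxyaryl group migrates in preference to hydride, the oxidisable phenol staying masked as its formate until the peracid has been washed out and methanolysis reveals it para to the methoxy group.

Step 7
Reactants: 13 2-(benzyloxy)-4-methoxyphenol
Product: 14 3-(benzyloxy)-2-hydroxy-5-methoxybenzaldehyde
Conditions: MgCl2, Et3N, (CH2O)n, MeCN, reflux
Reagents that add atoms: formaldehyde (as paraformaldehyde), C=O
Why: Magnesium-mediated ortho-formylation (Casnati–Skattebøl reaction) in which the magnesium phenoxide delivers formaldehyde to C6, the only free ortho position, and a second formaldehyde oxidises the hydroxymethyl stage to the aldehyde.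

Step 8
Reactants: 14 3-(benzyloxy)-2-hydroxy-5-methoxybenzaldehyde
Product: 15 2-(benzyloxy)-6-(hydroxymethyl)-4-methoxyphenol
Conditions: NaBH4, MeOH/THF, 0 °C
Reagents that add atoms: none
Why: Borohydride reduction of the aldehyde to the primary alcohol, no other reducible group being present.

Step 9
Reactants: 15 2-(benzyloxy)-6-(hydroxymethyl)-4-methoxyphenol
Product: 16 2-(benzyloxy)-6-({[tert-butyl(dimethyl)silyl]oxy}methyl)-4-methoxyphenol
Conditions: TBSCl (1.05 equiv), imidazole, CH2Cl2, 0 °C
Reagents that add atoms: tert-butyldimethylsilyl chloride, CC(C)(C)[Si](C)(C)Cl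
Why: Chemoselective O-silylation, since the primary benzylic alcohol reacts with TBSCl far faster than a phenol that is flanked by two ortho substituents.

Step 10
Reactants: 9 3-(benzyloxy)-5-methyl-2-(trimethylsilyl)phenyl trifluoromethanesulfonate; 16 2-(benzyloxy)-6-({[tert-butyl(dimethyl)silyl]oxy}methyl)-4-methoxyphenol; 17 carbon dioxide
Product: 22 2-(benzyloxy)-6-[2-(benzyloxy)-6-({[tert-butyl(dimethyl)silyl]oxy}methyl)-4-methoxyphenoxy]-4-methylbenzoic acid, via potassium phenoxide 18 (not isolated), via aryne 19 (not isolated), via arylpotassium 20 (not isolated), via potassium carboxylate 21 (not isolated)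
Conditions: 16 (1.3 equiv), KH, THF, 0 °C; then 18-crown-6, KF, CO2 (1 atm), 9 added slowly, 0 °C to rt; cold dilute HCl to pH 3
Reagents that add atoms: none
Why: Proposed new method: fluoride attacks silicon in 9 and expels triflate to give aryne 19, the crown-separated phenoxide 18 adds to the aryne carbon remote from the benzyloxy group, and the resulting aryl anion 20, flanked by two oxygen-bearing carbons, is captured by CO2 to give carboxylate 21, which is protonated on work-up. The closest known reaction types are the fluoride-promoted three-component coupling of arynes with amines and CO2 that gives anthranilic acids, the metal-free O-arylation of phenols by 2-silylaryl triflates, and the trapping of phenoxide–aryne adducts by a carbonyl group. No ring is closed and no stereocentre is created. Regiochemistry is the selectivity that matters, and it is secured by the inductively withdrawing C3 benzyloxy group of the aryne, which distorts the triple bond so that the nucleophile bonds to C1 and the negative charge develops at C2 next to oxygen. Carboxylation must outrun protonation, which is why the phenoxide is preformed with KH (only H2 is released), THF replaces the more acidic MeCN, and the solution is kept saturated with CO2 while 9 is added slowly as the limiting component. The ring B phenoxide has both ortho positions and the para position substituted, so it can react only at oxygen and cannot undergo Kolbe–Schmitt C-carboxylation.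

Step 11
Reactants: 22 2-(benzyloxy)-6-[2-(benzyloxy)-6-({[tert-butyl(dimethyl)silyl]oxy}methyl)-4-methoxyphenoxy]-4-methylbenzoic acid
Product: 23 methyl 2-(benzyloxy)-6-[2-(benzyloxy)-6-({[tert-butyl(dimethyl)silyl]oxy}methyl)-4-methoxyphenoxy]-4-methylbenzoate
Conditions: MeI, KHCO3, DMF, rt
Reagents that add atoms: iodomethane, CI
Why: SN2 O-alkylation of the carboxylate by MeI, which bypasses the steric shielding of the 2,6-disubstituted carbonyl group and touches neither the benzyl nor the silyl ethers.

Step 12
Reactants: 23 methyl 2-(benzyloxy)-6-[2-(benzyloxy)-6-({[tert-butyl(dimethyl)silyl]oxy}methyl)-4-methoxyphenoxy]-4-methylbenzoate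
Product: 24 methyl 2-[2-({[tert-butyl(dimethyl)silyl]oxy}methyl)-6-hydroxy-4-methoxyphenoxy]-6-hydroxy-4-methylbenzoate
Conditions: H2 (1 atm), 10% Pd/C, EtOAc, rt
Reagents that add atoms: none
Why: Catalytic hydrogenolysis cleaves both aryl benzyl ethers while the diaryl ether, the methyl ester and the benzylic silyl ether should survive in neutral EtOAc; it is placed before the esterification because the palmitate of the target is itself a benzylic ester that hydrogenolysis would cleave.

Step 13
Reactants: 24 methyl 2-[2-({[tert-butyl(dimethyl)silyl]oxy}methyl)-6-hydroxy-4-methoxyphenoxy]-6-hydroxy-4-methylbenzoate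
Product: 25 methyl 2-hydroxy-6-[2-hydroxy-6-(hydroxymethyl)-4-methoxyphenoxy]-4-methylbenzoate
Conditions: HF·pyridine, THF/pyridine, 0 °C to rt
Reagents that add atoms: none
Why: Fluoride-mediated desilylation of the primary TBS ether under buffered conditions that leave the methyl salicylate, the diaryl ether and both phenols untouched.

Step 14
Reactants: 25 methyl 2-hydroxy-6-[2-hydroxy-6-(hydroxymethyl)-4-methoxyphenoxy]-4-methylbenzoate; 26 palmitoyl chloride (hexadecanoyl chloride)
Product: 27 betaethrin E, methyl 2-hydroxy-6-{2-hydroxy-6-[(hexadecanoyloxy)methyl]-4-methoxyphenoxy}-4-methylbenzoate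
Conditions: 26 (1.05 equiv), 2,4,6-collidine, CH2Cl2, −40 °C to 0 °C
Reagents that add atoms: none
Why: Chemoselective O-acylation, since with a weak pyridine base that forms no phenoxide the primary alcohol is a much better nucleophile towards the acid chloride than the hindered ring B phenol or the hydrogen-bonded salicylate OH of ring A, as in the selective esterification of phenolic alcohols.

Compound list
1 | orcinol (5-methylbenzene-1,3-diol) | Cc1cc(O)cc(O)c1 | starting material
2 | 3-(benzyloxy)-5-methylphenol | Cc1cc(O)cc(OCc2ccccc2)c1 | intermediate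
3 | 3-(benzyloxy)-5-methylphenyl propan-2-ylcarbamate | Cc1cc(OCc2ccccc2)cc(OC(=O)NC(C)C)c1 | intermediate
4 | 3-(benzyloxy)-5-methylphenyl N-[tert-butyl(dimethyl)silyl]-N-(propan-2-yl)carbamate (not isolated) | Cc1cc(OCc2ccccc2)cc(OC(=O)N(C(C)C)[Si](C)(C)C(C)(C)C)c1 | intermediate
5 | 2-lithio derivative of 4, lithium at C2 between the two oxygen-bearing carbons (not isolated) | Cc1cc(OCc2ccccc2)c([Li])c(OC(=O)N(C(C)C)[Si](C)(C)C(C)(C)C)c1 | intermediate
6 | 3-(benzyloxy)-5-methyl-2-(trimethylsilyl)phenyl N-[tert-butyl(dimethyl)silyl]-N-(propan-2-yl)carbamate (not isolated) | Cc1cc(OCc2ccccc2)c([Si](C)(C)C)c(OC(=O)N(C(C)C)[Si](C)(C)C(C)(C)C)c1 | intermediate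
7 | 3-(benzyloxy)-5-methyl-2-(trimethylsilyl)phenyl propan-2-ylcarbamate | Cc1cc(OCc2ccccc2)c([Si](C)(C)C)c(OC(=O)NC(C)C)c1 | intermediate
8 | 3-(benzyloxy)-5-methyl-2-(trimethylsilyl)phenol (not isolated) | Cc1cc(O)c([Si](C)(C)C)c(OCc2ccccc2)c1 | intermediate
9 | 3-(benzyloxy)-5-methyl-2-(trimethylsilyl)phenyl trifluoromethanesulfonate | Cc1cc(OCc2ccccc2)c([Si](C)(C)C)c(OS(=O)(=O)C(F)(F)F)c1 | intermediate
10 | 2-hydroxy-4-methoxybenzaldehyde | COc1ccc(C=O)c(O)c1 | starting material
11 | 2-(benzyloxy)-4-methoxybenzaldehyde | COc1ccc(C=O)c(OCc2ccccc2)c1 | intermediate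
12 | 2-(benzyloxy)-4-methoxyphenyl formate (not isolated) | COc1ccc(OC=O)c(OCc2ccccc2)c1 | intermediate
13 | 2-(benzyloxy)-4-methoxyphenol | COc1ccc(O)c(OCc2ccccc2)c1 | intermediate
14 | 3-(benzyloxy)-2-hydroxy-5-methoxybenzaldehyde | COc1cc(C=O)c(O)c(OCc2ccccc2)c1 | intermediate
15 | 2-(benzyloxy)-6-(hydroxymethyl)-4-methoxyphenol | COc1cc(CO)c(O)c(OCc2ccccc2)c1 | intermediate
16 | 2-(benzyloxy)-6-({[tert-butyl(dimethyl)silyl]oxy}methyl)-4-methoxyphenol | COc1cc(CO[Si](C)(C)C(C)(C)C)c(O)c(OCc2ccccc2)c1 | intermediate
17 | carbon dioxide | O=C=O | starting material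
18 | potassium 2-(benzyloxy)-6-({[tert-butyl(dimethyl)silyl]oxy}methyl)-4-methoxyphenoxide (not isolated) | COc1cc(CO[Si](C)(C)C(C)(C)C)c([O-])c(OCc2ccccc2)c1.[K+] | intermediate
19 | 3-(benzyloxy)-5-methylbenzyne (not isolated) | CC1=CC#CC(OCc2ccccc2)=C1 | intermediate
20 | arylpotassium adduct, potassium at C1 of ring A between the benzyloxy-bearing and aryloxy-bearing carbons (not isolated) | Cc1cc(OCc2ccccc2)c([K])c(Oc2c(CO[Si](C)(C)C(C)(C)C)cc(OC)cc2OCc2ccccc2)c1 | intermediate
21 | potassium salt of acid 22 (not isolated) | Cc1cc(OCc2ccccc2)c(C(=O)[O-])c(Oc2c(CO[Si](C)(C)C(C)(C)C)cc(OC)cc2OCc2ccccc2)c1.[K+] | intermediate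
22 | 2-(benzyloxy)-6-[2-(benzyloxy)-6-({[tert-butyl(dimethyl)silyl]oxy}methyl)-4-methoxyphenoxy]-4-methylbenzoic acid | Cc1cc(OCc2ccccc2)c(C(=O)O)c(Oc2c(CO[Si](C)(C)C(C)(C)C)cc(OC)cc2OCc2ccccc2)c1 | intermediate
23 | methyl 2-(benzyloxy)-6-[2-(benzyloxy)-6-({[tert-butyl(dimethyl)silyl]oxy}methyl)-4-methoxyphenoxy]-4-methylbenzoate | Cc1cc(OCc2ccccc2)c(C(=O)OC)c(Oc2c(CO[Si](C)(C)C(C)(C)C)cc(OC)cc2OCc2ccccc2)c1 | intermediate
24 | methyl 2-[2-({[tert-butyl(dimethyl)silyl]oxy}methyl)-6-hydroxy-4-methoxyphenoxy]-6-hydroxy-4-methylbenzoate | Cc1cc(O)c(C(=O)OC)c(Oc2c(CO[Si](C)(C)C(C)(C)C)cc(OC)cc2O)c1 | intermediate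
25 | methyl 2-hydroxy-6-[2-hydroxy-6-(hydroxymethyl)-4-methoxyphenoxy]-4-methylbenzoate | Cc1cc(O)c(C(=O)OC)c(Oc2c(CO)cc(OC)cc2O)c1 | intermediate
26 | palmitoyl chloride (hexadecanoyl chloride) | CCCCCCCCCCCCCCCC(=O)Cl | starting material
27 | betaethrin E, methyl 2-hydroxy-6-{2-hydroxy-6-[(hexadecanoyloxy)methyl]-4-methoxyphenoxy}-4-methylbenzoate | CCCCCCCCCCCCCCCC(=O)OCc1cc(OC)cc(O)c1Oc1cc(C)cc(O)c1C(=O)OC | target

Total step count: 14. Longest linear sequence: 10 steps (steps 5 to 14, from 10 to 27); the ring A branch (steps 1 to 4) joins at step 10.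

Steps most likely to fail

Step 10. The aryl anion may be protonated before it meets CO2, or the phenoxide may be held back as its carbonate while the aryne is consumed by other pathways. The fallback makes the two bonds separately by known chemistry. It leaves the route at aryllithium 5, which is quenched with methyl chloroformate in place of TMSCl. This gives the N-silylated ester methyl 2-(benzyloxy)-6-({[tert-butyl(dimethyl)silyl](propan-2-yl)carbamoyl}oxy)-4-methylbenzoate F1 and, after the same acidic work-up, methyl 2-(benzyloxy)-4-methyl-6-[(propan-2-ylcarbamoyl)oxy]benzoate F2. Et2NH/DBU then releases methyl 2-(benzyloxy)-6-hydroxy-4-methylbenzoate F3, and Tf2O/pyridine converts it into methyl 2-(benzyloxy)-4-methyl-6-{[(trifluoromethyl)sulfonyl]oxy}benzoate F4. Palladium-catalysed diaryl ether formation between this electron-poor ortho-ester triflate and phenol 16 (Pd(OAc)2, tBuXPhos, K3PO4, toluene, 100 °C; Buchwald–Hartwig-type C–O coupling) comes back to the route at methyl ester 23.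

Step 14. Chemoselectivity may be lost through competing esterification of the ring B phenol. The fallback reverses the polarity of the esterification: triol 25 is treated with palmitic acid, PPh3 and diisopropyl azodicarboxylate in THF (Mitsunobu esterification). Only the primary alcohol is activated as an oxyphosphonium ion, and the carboxylate, far more acidic than either phenol, acts as the nucleophile. This should give 27 directly and makes no new compound (F0).

Step 7. Formylation may stall because the ortho benzyloxy group chelates magnesium and slows delivery of formaldehyde, with O-methoxymethylation competing on long heating. In the fallback, phenol 13 is condensed with phenylboronic acid and paraformaldehyde (cat. propionic acid, toluene, reflux with water removal) to give the cyclic boronate 8-(benzyloxy)-6-methoxy-2-phenyl-4H-1,3,2-benzodioxaborinine F5. Transesterification with propane-1,3-diol releases diol 15, so the route is rejoined after step 8 without passing through aldehyde 14.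

Further compounds
F1 | step 10 | methyl 2-(benzyloxy)-6-({[tert-butyl(dimethyl)silyl](propan-2-yl)carbamoyl}oxy)-4-methylbenzoate | Cc1cc(OCc2ccccc2)c(C(=O)OC)c(OC(=O)N(C(C)C)[Si](C)(C)C(C)(C)C)c1
F2 | step 10 | methyl 2-(benzyloxy)-4-methyl-6-[(propan-2-ylcarbamoyl)oxy]benzoate | Cc1cc(OCc2ccccc2)c(C(=O)OC)c(OC(=O)NC(C)C)c1
F3 | step 10 | methyl 2-(benzyloxy)-6-hydroxy-4-methylbenzoate | Cc1cc(O)c(C(=O)OC)c(OCc2ccccc2)c1
F4 | step 10 | methyl 2-(benzyloxy)-4-methyl-6-{[(trifluoromethyl)sulfonyl]oxy}benzoate | Cc1cc(OCc2ccccc2)c(C(=O)OC)c(OS(=O)(=O)C(F)(F)F)c1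
F0 | step 14 | none | none
F5 | step 7 | 8-(benzyloxy)-6-methoxy-2-phenyl-4H-1,3,2-benzodioxaborinine | COc1cc2c(c(OCc3ccccc3)c1)OB(c1ccccc1)OC2
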